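The numbers in the tables come from a simulation for substances that don't exist; the scatter is artificial.

- How much product does doubling the reagent buy by 15 h, and is the flask with 3.00 M of reagent worth charging instead of repeating Saturday's 1.5 M?

| flask | substrate | reagent | free catalyst | remark | time |
|---|---|---|---|---|---|
| Saturday's | 1.5 M | 1.5 M | 30 mM | run made earlier |  |
| flask | 1.5 M | 3.00 M | 30 mM |  | 15 h |

Saturday's run (percent of the substrate charged)

| time / h | product / % | substrate / % |
|---|---|---|
| 3.00 | 1.7 | 98.2 |
| 6.00 | 2.9 | 95.3 |
| 10.0 | 6.0 | 93.6 |
| 12.0 | 6.6 | 91.7 |

(scatter of a reading: 0.5 percentage points)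



- concentration of product at 15 h, in M
- concentration of substrate at 15 h, in M
- concentration of reagent at 15 h, in M

- Saturday's product readings climb steadily, so carry the last one in a straight line to the asked time: that estimate gives 0.124 M of product, which you call the base b.
- Now work in common logarithms: log(P/b) = n log(c/s), where P is the product at the asked time, c the reagent charged, s Saturday's reagent charge and n the apparent order in reagent.
- Doubling the reagent charge moves log P by 0.301 per unit of n, about ten times the 0.0329 that the scatter puts on the log of Saturday's last reading, so the new flask can give a reading of n: charge it.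
- Saturday's run has one reagent charge, so it cannot give n; order zero means b, and order one means 0.248 M.
- My own reckoning takes the middle of that range in logarithms, n = 0.5, which gives 0.175 M of product.
- The forecast differs: 0.24 M of product, 1.25 M of substrate and 2.76 M of reagent, with the caution that “first order is an assumption”.
- The flask gives 0.180 M of product, 1.31 M of substrate and 2.80 M of reagent.

    reagent + free catalyst ⇌ catalyst intermediate A (K = 0.380 L mol⁻¹, k = 9.60 × 10⁻⁴ L mol⁻¹ s⁻¹)
    substrate + catalyst intermediate A ⇌ catalyst intermediate B (K = 0.260 L mol⁻¹, k = 0.00860 L mol⁻¹ s⁻¹)
    catalyst intermediate B → by-product + catalyst intermediate C (k = 0.00110 s⁻¹)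
    catalyst intermediate C ⇌ free catalyst + product (K = 0.500 M, k = 5.20 × 10⁻⁴ s⁻¹)

- The forecast's product is 1.33 times the flask's. Set against b, the flask's product reads n = 0.544, lower than order one. Now take the neighbouring flask, the same flask but with 1.8 M of reagent: b times (1.8/1.5) to the power n gives 0.137 M of product. That flask holds 0.146 M of product at 15 h, with 1.34 M of substrate left.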